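**Retrosynthetic overview** (ring atoms numbered as in the target name: C1 = CBr(CH2Br), C2 = CHCl, C3 = CH2, C4 = CHCl, C5 = C(CH3)(CH=CHCl), C6 = CH2)
- Late stage: C1–Br and CH2–Br from Br2 addition to a C1 methylidene; the Z-chloroalkene from cross-metathesis of a C5 vinyl group; both C–Cl bonds from double inversion of a cis-2,4-diol.
- Key disconnection: C1–C2 and C4–C5 together, a redox-neutral [3+3] annulation of propane-1,3-diol (C2–C3–C4) with a silyl-capped allene–CH2–alkyne (C5–C6–C1 plus the methyl, vinyl and exocyclic carbons).
- Enabling feature: the cyclohexane is two 1,3-difunctional C3 halves. C2 and C4 are heteroatom-bearing CH carbons 1,3 to each other (a latent propane-1,3-diol). C5 is a methyl/vinyl quaternary carbon next to a carbinol (what a 1,1-disubstituted allene delivers by reverse allylation). C1 is a 1,1-disubstituted alkene carbon next to a carbinol (what an alkyne delivers by vinylation).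
- Only one ring is formed, in the key step; the SiMe3 cap on the alkyne is temporary and leaves in step 6.

Key step: step 3

Assumption (remark on the chemistry): the sense of asymmetric induction of the chiral ruthenium catalyst in step 3 cannot be predicted, so the SEGPHOS antipode is fixed by a first experiment; all structures are drawn for the required (3R,4S) series.

Step 1
Reactants: 1 ethynyl(trimethyl)silane; 2 1,4-dichlorobut-2-yne
Product: 4 (6-chlorohexa-1,4-diyn-1-yl)(trimethyl)silane, via alkynylmagnesium bromide 3 (not isolated)
Conditions: EtMgBr (1.0 equiv), THF, 0 → 40 °C; then 2 (3 equiv), CuCl (5 mol %), THF, 50 °C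
Reagents that add atoms: ethylmagnesium bromide, CC[Mg]Br (its MgBr is carried only by 3)
Why: Copper-catalysed coupling of an alkynyl Grignard reagent with a propargylic chloride (the classical skipped-diyne synthesis) should proceed by direct SN2 substitution, and the excess of the symmetrical dichloride should hold it at monosubstitution.

Step 2
Reactants: 4 (6-chlorohexa-1,4-diyn-1-yl)(trimethyl)silane
Product: 5 trimethyl(4-methylhexa-4,5-dien-1-yn-1-yl)silane
Conditions: MeMgBr (1.2 equiv), CuBr·SMe2 (10 mol %), THF, −40 → 0 °C
Reagents that add atoms: methylmagnesium bromide, C[Mg]Br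
Why: Copper-catalysed anti-SN2′ substitution of a primary propargylic chloride by a Grignard reagent is the standard route to 1,1-disubstituted allenes; no stereocentre is formed and the silyl-capped alkyne should be inert.

Step 3
Reactants: 5 trimethyl(4-methylhexa-4,5-dien-1-yn-1-yl)silane; 6 propane-1,3-diol
Product: 9 (1S,3R,4S,6E)-4-ethenyl-4-methyl-6-[(trimethylsilyl)methylidene]cyclohexane-1,3-diol, via acyclic diol 7 (not isolated), via hydroxy aldehyde 8 (not isolated)
Conditions: RuH2(CO)(PPh3)3 (5 mol %), SEGPHOS (5 mol %, antipode as stated in the assumption), CF3CO2H (5 mol %), THF (0.05 M), 95 °C, sealed tube; 6 (3 equiv), 5 added over 8 h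
Reagents that add atoms: none
Why: Proposed new method: one divalent ruthenium hydride should run two redox-triggered carbonyl additions in sequence: it dehydrogenates one CH2OH of 6, hydrometalates the terminal C=C of the allene to an allylruthenium that adds through its methyl-bearing carbon in a closed chair (giving 7), then dehydrogenates the second CH2OH to 8 and returns the hydride by reversible syn-hydrometalation of the silylalkyne, the vinylruthenium with the metal on the internal carbon inserting the tethered aldehyde. The closest known reaction types are the ruthenium-catalysed coupling of 1,1-disubstituted allenes with primary alcohols (anti-selective, all-carbon quaternary centres), the ruthenium-catalysed alkyne–alcohol coupling to allylic alcohols (including an intramolecular ynal case) and the two-directional double allylation of propane-1,3-diol; their merger into a [3+3] annulation is untested. The cyclohexane closes in a 6-exo-dig sense, and syn addition of H and carbon across the alkyne should leave the SiMe3 group E on the exocyclic alkene. C3 and C4 of 9 (OH cis to CH3) should follow from the (E)-allylruthenium, favoured by rapid E/Z equilibration, reacting in the chair with the aldehyde substituent equatorial, and their absolute sense from the chiral bisphosphine on ruthenium. C1 of 9 is set under substrate control: the forming C–O bond is held in the plane of the exocyclic alkene (pseudo-equatorial) on a chair that keeps the C3–O bond equatorial, which should give the cis-1,3-diol. The step needs 1:1 annulation over 2:1 coupling and carbon–carbon bond formation at the methyl-bearing allene carbon and the internal alkyne carbon; the first is secured by the intramolecular second addition, slow addition of 5 and excess 6, the second by the 1,1-disubstitution of the allene, the one-carbon tether and the SiMe3 cap, which also blocks terminal-alkyne side reactions.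

Step 4
Reactants: 9 (1S,3R,4S,6E)-4-ethenyl-4-methyl-6-[(trimethylsilyl)methylidene]cyclohexane-1,3-diol
Product: 10 {(E)-[(2R,4S,5S)-2,4-dichloro-5-ethenyl-5-methylcyclohexylidene]methyl}(trimethyl)silane
Conditions: PPh3 (3 equiv), NCS (3 equiv), THF, 0 → 45 °C
Reagents that add atoms: N-chlorosuccinimide, ClN1C(=O)CCC1=O
Why: Appel-type deoxychlorination with SN2 inversion at both carbinol carbons should turn the cis-diol (OH cis to CH3) into the cis-dichloride (Cl cis to the vinyl group); this reagent pair has close precedent for inverting a cyclohexanol next to a methyl/vinyl quaternary carbon, and the SiMe3 group on the exocyclic alkene blocks SN2′ attack and disfavours ionisation at the allylic carbon.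

Step 5
Reactants: 10 {(E)-[(2R,4S,5S)-2,4-dichloro-5-ethenyl-5-methylcyclohexylidene]methyl}(trimethyl)silane
Product: 11 {(E)-[(2R,4S,5S)-2,4-dichloro-5-[(Z)-2-chloroethenyl]-5-methylcyclohexylidene]methyl}(trimethyl)silane
Conditions: (Z)-ClCH=CHCl (5 equiv), Mo(NC6F5)(CHCMe2Ph)(2,5-Me2NC4H2)(O-2,6-(2,4,6-iPr3C6H2)2C6H3) (5 mol %), C6H6, 22 °C
Reagents that add atoms: (Z)-1,2-dichloroethene, Cl/C=C\Cl
Why: Kinetically Z-selective cross-metathesis with (Z)-1,2-dichloroethene on a monoaryloxide pyrrolide molybdenum alkylidene should convert the monosubstituted vinyl group into the Z-alkenyl chloride; the alkylidene formed from 10 is of the same neopentylidene type as the neophylidene of the precatalyst, and the trisubstituted vinylsilane should not take part.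

Step 6
Reactants: 11 {(E)-[(2R,4S,5S)-2,4-dichloro-5-[(Z)-2-chloroethenyl]-5-methylcyclohexylidene]methyl}(trimethyl)silane
Product: 12 (1S,2S,4R)-2,4-dichloro-1-[(Z)-2-chloroethenyl]-1-methyl-5-methylidenecyclohexane
Conditions: CF3CO2H (5 equiv), CH2Cl2, 0 °C; aq. NaHCO3 work-up
Reagents that add atoms: none
Why: Acid-mediated ipso-protodesilylation of a vinylsilane: protonation at the silicon-bearing carbon is steered by the β-silicon effect and loss of the silyl group should restore the exocyclic double bond in place, leaving the allylic and alkenyl chlorides and all stereocentres untouched.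

Step 7
Reactants: 12 (1S,2S,4R)-2,4-dichloro-1-[(Z)-2-chloroethenyl]-1-methyl-5-methylidenecyclohexane
Product: 13 (1S,2R,4S,5S)-1-bromo-1-(bromomethyl)-2,4-dichloro-5-[(Z)-2-chloroethenyl]-5-methylcyclohexane
Conditions: Br2 (1.0 equiv), CH2Cl2, −78 °C, dark
Reagents that add atoms: bromine, BrBr
Why: Electrophilic anti-addition of bromine to the 1,1-disubstituted alkene (far more nucleophilic than the Z-chloroalkene) should give the 1-bromo-1-(bromomethyl) unit; C1 is set under substrate control, the larger CH2Br group taking the equatorial and the tertiary bromine the axial position on the chair with both chlorines equatorial, which is also the thermodynamically preferred epimer.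

**Compound list**
1 | ethynyl(trimethyl)silane | C#C[Si](C)(C)C | starting material
2 | 1,4-dichlorobut-2-yne | ClCC#CCCl | starting material
3 | bromo[(trimethylsilyl)ethynyl]magnesium | C[Si](C)(C)C#C[Mg]Br | intermediate
4 | (6-chlorohexa-1,4-diyn-1-yl)(trimethyl)silane | C[Si](C)(C)C#CCC#CCCl | intermediate
5 | trimethyl(4-methylhexa-4,5-dien-1-yn-1-yl)silane | C[Si](C)(C)C#CCC(C)=C=C | intermediate
6 | propane-1,3-diol | OCCCO | starting material
7 | (3R,4S)-4-ethenyl-4-methyl-7-(trimethylsilyl)hept-6-yne-1,3-diol | OCC[C@@H](O)[C@](C)(C=C)CC#C[Si](C)(C)C | intermediate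
8 | (3R,4S)-4-ethenyl-3-hydroxy-4-methyl-7-(trimethylsilyl)hept-6-ynal | O=CC[C@@H](O)[C@](C)(C=C)CC#C[Si](C)(C)C | intermediate
9 | (1S,3R,4S,6E)-4-ethenyl-4-methyl-6-[(trimethylsilyl)methylidene]cyclohexane-1,3-diol | C[C@@]1(C=C)C/C(=C\[Si](C)(C)C)[C@@H](O)C[C@H]1O | intermediate
10 | {(E)-[(2R,4S,5S)-2,4-dichloro-5-ethenyl-5-methylcyclohexylidene]methyl}(trimethyl)silane | C[C@@]1(C=C)C/C(=C\[Si](C)(C)C)[C@H](Cl)C[C@@H]1Cl | intermediate
11 | {(E)-[(2R,4S,5S)-2,4-dichloro-5-[(Z)-2-chloroethenyl]-5-methylcyclohexylidene]methyl}(trimethyl)silane | C[C@@]1(/C=C\Cl)C/C(=C\[Si](C)(C)C)[C@H](Cl)C[C@@H]1Cl | intermediate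
12 | (1S,2S,4R)-2,4-dichloro-1-[(Z)-2-chloroethenyl]-1-methyl-5-methylidenecyclohexane | C[C@@]1(/C=C\Cl)CC(=C)[C@H](Cl)C[C@@H]1Cl | intermediate
13 | (1S,2R,4S,5S)-1-bromo-1-(bromomethyl)-2,4-dichloro-5-[(Z)-2-chloroethenyl]-5-methylcyclohexane | C[C@@]1(/C=C\Cl)C[C@@](Br)(CBr)[C@H](Cl)C[C@@H]1Cl | target

Total step count: 7. Longest linear sequence: 7 steps (1 → 13).

**Steps most likely to fail**

1. Step 3 (proposed new method). The cascade may halt after the first addition, the alkyne may be isomerised or reduced, 2:1 coupling may outrun ring closure, and asymmetric induction at ruthenium is unproven. The fallback makes the two bonds one at a time with known reactions; it sets out from 5 and comes back at 9. Allene 5 is coupled with 3-[(tert-butyldimethylsilyl)oxy]propan-1-ol under a cyclometalated iridium–PhanePhos catalyst ([Ir(cod)Cl]2, PhanePhos, THF, 70 °C), an alcohol-mediated allene hydrometalation–carbonyl addition known for 1,1-disubstituted allenes. This should give (3R,4S)-1-[(tert-butyldimethylsilyl)oxy]-4-ethenyl-4-methyl-7-(trimethylsilyl)hept-6-yn-3-ol F1. Acidic methanolysis (CSA, MeOH, 0 °C) frees diol 7, and TEMPO/PhI(OAc)2 oxidises only its primary alcohol to 8. A reductive ynal cyclisation with zerovalent nickel (Ni(cod)2, PBu3, Et3SiH, THF) closes the ring to (1R,2S,4E,5S)-2-ethenyl-2-methyl-5-[(triethylsilyl)oxy]-4-[(trimethylsilyl)methylidene]cyclohexan-1-ol F2, and PPTS/MeOH returns 9.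

2. Step 4. Substitution at the neopentylic carbinol may be outrun by elimination towards the neighbouring CH2, or the reaction may stall after the allylic chloride is formed. The fallback treats the two carbinols separately; it sets out from 9 and comes back at 10. With PPh3/NCS (1.1 equiv each, THF, −20 °C) only the allylic carbinol should be chlorinated, giving (1R,2S,4E,5R)-5-chloro-2-ethenyl-2-methyl-4-[(trimethylsilyl)methylidene]cyclohexan-1-ol F3. The hindered alcohol is then converted (Tf2O, pyridine, CH2Cl2, −40 °C) into (1R,2S,4E,5R)-5-chloro-2-ethenyl-2-methyl-4-[(trimethylsilyl)methylidene]cyclohexyl trifluoromethanesulfonate F4. Displacement with Bu4NCl (toluene, 0 °C → room temperature), the strongest nucleofuge with a naked chloride, should return 10 with inversion.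

3. Step 5. The alkylidene may not form at the vinyl group on the quaternary carbon (no turnover), or Z selectivity may erode through secondary metathesis. The fallback replaces metathesis by cleavage and olefination; it sets out from 10 and comes back at 11. Lemieux–Johnson oxidation (OsO4 2 mol %, NaIO4, 2,6-lutidine, dioxane/H2O) should cleave the monosubstituted vinyl group only, because the trisubstituted vinylsilane is deactivated by the allylic chlorine and shielded by SiMe3. This gives (1S,2S,4R,5E)-2,4-dichloro-1-methyl-5-[(trimethylsilyl)methylidene]cyclohexane-1-carbaldehyde F5, which cannot enolise. Wittig chloromethylenation (Ph3PCH2Cl chloride, NaHMDS, THF, −78 °C), with chromatographic separation of the Z isomer, returns 11.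

Further compounds
F1 | step 3 | (3R,4S)-1-[(tert-butyldimethylsilyl)oxy]-4-ethenyl-4-methyl-7-(trimethylsilyl)hept-6-yn-3-ol | CC(C)(C)[Si](C)(C)OCC[C@@H](O)[C@](C)(C=C)CC#C[Si](C)(C)C
F2 | step 3 | (1R,2S,4E,5S)-2-ethenyl-2-methyl-5-[(triethylsilyl)oxy]-4-[(trimethylsilyl)methylidene]cyclohexan-1-ol | C[C@@]1(C=C)C/C(=C\[Si](C)(C)C)[C@@H](O[Si](CC)(CC)CC)C[C@H]1O
F3 | step 4 | (1R,2S,4E,5R)-5-chloro-2-ethenyl-2-methyl-4-[(trimethylsilyl)methylidene]cyclohexan-1-ol | C[C@@]1(C=C)C/C(=C\[Si](C)(C)C)[C@H](Cl)C[C@H]1O
F4 | step 4 | (1R,2S,4E,5R)-5-chloro-2-ethenyl-2-methyl-4-[(trimethylsilyl)methylidene]cyclohexyl trifluoromethanesulfonate | C[C@@]1(C=C)C/C(=C\[Si](C)(C)C)[C@H](Cl)C[C@H]1OS(=O)(=O)C(F)(F)F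
F5 | step 5 | (1S,2S,4R,5E)-2,4-dichloro-1-methyl-5-[(trimethylsilyl)methylidene]cyclohexane-1-carbaldehyde | C[C@@]1(C=O)C/C(=C\[Si](C)(C)C)[C@H](Cl)C[C@@H]1Cl
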